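**Remark (assumption):** the target SMILES has no stereocentre and no stereogenic double bond (C16 of the chain carries two identical methyl groups). Gentiside D is achiral, so "single enantiomer" requires no stereocontrol. Chain carbons are counted from the ester OCH2 (C1) to the isopropyl CH (C16).

**Plan**
1. Cuts: the ester O–C1 bond on the alkyl side, then the unfunctionalised chain bond C14–C15. This gives 2,3-dihydroxybenzoic acid + Br(CH2)14–CH2CH(CH3)2, and then Br(CH2)14CO2H + HO2C–CH2CH(CH3)2.
2. Forward: ω-pentadecalactone is opened by HBr to 15-bromopentadecanoic acid. A crossed Kolbe electrolysis with isovaleric acid then joins C14 to C15, with both carboxyl carbons lost as CO2. The resulting bromide O-alkylates the carboxylate of unprotected 2,3-dihydroxybenzoic acid.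
3. Enabling feature: the C14–C15 bond has a CH2 on each side, with no α-branch and no heteroatom, so both fragments are primary, non-stabilised radicals and suit anodic radical coupling. The iso branch is β to the carboxyl of the C5 acid.
4. The catechol ring (the benzene ring bearing C2–OH and C3–OH), which would not survive an anode, is attached only after the electrolysis. A C–Br bond that is inert at Pt stands in for the ester oxygen, and no protecting group is used.
5. Stereochemistry: none to set.

Key step: step 2

**Step 1**
Reactants: 1 ω-pentadecalactone (oxacyclohexadecan-2-one)
Product: 2 15-bromopentadecanoic acid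
Conditions: HBr (33% in AcOH, 5 equiv), conc. H2SO4 (cat.), 90 °C, sealed vessel; H2O; recrystallisation from hexane
Reagents that add atoms: hydrogen bromide, Br
Why: Acid-promoted alkyl–oxygen cleavage of the lactone, in which bromide attacks the O–CH2 carbon of the protonated ester by SN2 (any ω-hydroxy or ω-acetoxy acid formed by acidolysis is converted into the bromide under the same conditions); this is the standard HBr opening of lactones to ω-bromo acids.

**Step 2**
Reactants: 2 15-bromopentadecanoic acid (1 equiv); 3 3-methylbutanoic acid (isovaleric acid, 6 equiv)
Product: 6 1-bromo-16-methylheptadecane, via 14-bromotetradecyl radical 4 (not isolated), via 2-methylpropyl radical 5 (not isolated)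
Conditions: KOH (5 mol% of total CO2H), MeOH, undivided cell, smooth Pt anode / Pt cathode, constant current ca. 0.3 A cm⁻², 45–50 °C, until the solution turns slightly alkaline; evaporation, hexane/silica plug
Reagents that add atoms: none
Why: Crossed Kolbe electrolysis (anodic decarboxylative radical–radical coupling): both carboxylates are oxidised by one electron at the Pt anode, the acyloxy radicals lose CO2, and the primary radicals 4 and 5 combine in the dense radical layer at the electrode to form the C14–C15 bond, while methanol is reduced to H2 at the cathode. The closest known reaction type is the classical mixed Kolbe synthesis of iso-branched fatty chains from a short branched acid and an ω-functionalised long-chain acid, ω-bromo acids included. No ring is closed and no stereocentre is formed. The step needs cross-coupling over homo-coupling, which the sixfold excess of cheap 3 should secure statistically; its homodimer 2,5-dimethylhexane is volatile, and the homodimer of 2, 1,28-dibromooctacosane, is a far less soluble solid that should be removable by crystallisation or a silica plug. It also needs the one-electron radical pathway rather than the two-electron Hofer–Moest carbocation pathway, which is secured because both radicals are primary with no α-substituent or α-heteroatom, and by high current density at smooth Pt in weakly acidic methanol. The primary C–Br bond lies thirteen CH2 groups from the radical centre, is not oxidised at the anode, is not reduced at a Pt cathode where H2 evolution dominates, and meets only a low methoxide concentration, so it should survive.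

**Step 3**
Reactants: 6 1-bromo-16-methylheptadecane (1 equiv); 7 2,3-dihydroxybenzoic acid (1.5 equiv)
Product: 9 gentiside D (16-methylheptadecyl 2,3-dihydroxybenzoate), via potassium 2,3-dihydroxybenzoate 8 (not isolated)
Conditions: KHCO3 (1.5 equiv), DMF, Ar, rt 30 min, then 6, 65 °C; dilute HCl work-up
Reagents that add atoms: none
Why: Chemoselective SN2 O-alkylation of a carboxylate, since bicarbonate deprotonates only the CO2H (pKa about 3) and neither phenol (the 2-OH is also hydrogen-bonded to the carbonyl), so the carboxylate is the only anionic nucleophile towards the primary bromide; this is the bicarbonate/DMF esterification of hydroxybenzoic acids with alkyl halides.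

**Compound list**
1 | ω-pentadecalactone (oxacyclohexadecan-2-one) | O=C1CCCCCCCCCCCCCCO1 | starting material
2 | 15-bromopentadecanoic acid | OC(=O)CCCCCCCCCCCCCCBr | intermediate
3 | 3-methylbutanoic acid (isovaleric acid) | CC(C)CC(=O)O | starting material
4 | 14-bromotetradecyl radical | [CH2]CCCCCCCCCCCCCBr | intermediate
5 | 2-methylpropyl radical | [CH2]C(C)C | intermediate
6 | 1-bromo-16-methylheptadecane | CC(C)CCCCCCCCCCCCCCCBr | intermediate
7 | 2,3-dihydroxybenzoic acid | OC(=O)c1cccc(O)c1O | starting material
8 | potassium 2,3-dihydroxybenzoate | [K+].[O-]C(=O)c1cccc(O)c1O | intermediate
9 | gentiside D (16-methylheptadecyl 2,3-dihydroxybenzoate) | CC(C)CCCCCCCCCCCCCCCOC(=O)c1cccc(O)c1O | target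

**Total step count:** 3
**Longest linear sequence:** 3 (1 → 2 → 6 → 9)

**Steps most likely to fail, with fallbacks**

1. Step 2 (crossed Kolbe electrolysis). The risks are statistical homo-coupling that lowers the cross-coupled share, over-oxidation of the radicals to carbocations (methyl ethers, alkenes), passivation of the anode by a film, and slow methanolysis of the C–Br bond during a long electrolysis. The fallback replaces the radical C14–C15 union by a polar C15–C16 union that keeps all fifteen carbons of 2. It sets out from 2: isopropylmagnesium bromide (3 equiv, the first deprotonating the acid) with catalytic Li2CuCl4 in THF/NMP at −20 to 0 °C should couple at the bromide terminus of the magnesium carboxylate (copper-catalysed sp3–sp3 Grignard coupling) to give 16-methylheptadecanoic acid F1. Reduction with BH3·THF (0 °C to rt) should give 16-methylheptadecan-1-ol F2. An Appel reaction (CBr4, PPh3, CH2Cl2, 0 °C) then returns the route at 6.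

2. Step 3 (protecting-group-free carboxylate alkylation). The risks are competing O-alkylation of a phenol, air oxidation of the catechol to the o-quinone in the basic medium, and a sluggish SN2 reaction of the long-chain bromide. The fallback moves from chemoselectivity to protection. It sets out from 6: alkylation of the caesium salt of commercial 2,3-bis(benzyloxy)benzoic acid (OC(=O)c1cccc(OCc2ccccc2)c1OCc1ccccc1; Cs2CO3, DMF, 60 °C) should give 16-methylheptadecyl 2,3-bis(benzyloxy)benzoate F3. Hydrogenolysis (H2, Pd/C, EtOAc/EtOH, rt) should remove both benzyl groups without touching the ester and returns the route at 9.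

3. Step 1 (HBr opening of the macrolactone). The risks are incomplete alkyl–oxygen cleavage, acid-catalysed oligoesterification of the ring-opened hydroxy acid, and partial capture as the ω-acetate. The fallback separates ring opening from bromination. It sets out from 1: methanolysis (NaOMe cat., MeOH, reflux) should give methyl 15-hydroxypentadecanoate F4. An Appel reaction (CBr4, PPh3, CH2Cl2, 0 °C) should give methyl 15-bromopentadecanoate F5. Mild saponification (LiOH, THF/H2O, 0 °C to rt, then HCl) returns the route at 2.

**Further compounds**
F1 | step 2 | 16-methylheptadecanoic acid | CC(C)CCCCCCCCCCCCCCC(=O)O
F2 | step 2 | 16-methylheptadecan-1-ol | CC(C)CCCCCCCCCCCCCCCO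
F3 | step 3 | 16-methylheptadecyl 2,3-bis(benzyloxy)benzoate | CC(C)CCCCCCCCCCCCCCCOC(=O)c1cccc(OCc2ccccc2)c1OCc1ccccc1
F4 | step 1 | methyl 15-hydroxypentadecanoate | COC(=O)CCCCCCCCCCCCCCO
F5 | step 1 | methyl 15-bromopentadecanoate | COC(=O)CCCCCCCCCCCCCCBr
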